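The data stem from a simulated flask on assumed constants; the scatter is artificial.

The ash run, with 0.43 M of reagent, ended at 5.00 min with bis adduct at 1.8% beside mono adduct at 9.3%, and that pair was the one I reckoned from.

| setting | ash | delta | alpha |
|---|---|---|---|
| solid substrate | 0.68 M | 0.68 M | 0.68 M |
| reagent | 0.43 M | 0.340 M | 2.04 M |
| remark | run made earlier |  |  |
| time |  | 5.0 min | 5.0 min |

ash run (percent of the solid substrate charged)

| time / min | bis adduct / % | mono adduct / % |
|---|---|---|
| 0.417 | 0 | 1.6 |
| 0.833 | 0 | 0.8 |
| 1.33 | 0 | 1.5 |
| 2.50 | 0.1 | 6.3 |
| 5.00 | 1.8 | 9.3 |

(standard deviation of a reading: 1 percentage point)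

- solid, in amounts per volume of the solution: solid substrate
- at the start none of the solid substrate is in solution

- which of these holds the largest part of the solid substrate at the end of delta (mono adduct / bis adduct / other mono adduct / solid substrate)
- which of these holds the largest part of the solid substrate at the end of alpha (mono adduct / bis adduct / other mono adduct / solid substrate)
- amount of bis adduct at the end of alpha, in percent of the solid substrate charged

I read 0.450 L mol⁻¹ as the bis ratio, bis adduct over mono adduct at the end per unit of c(reagent) charged. It is a loose reading, since the bis figure carries a scatter of 1 percentage point, and it leaves out other mono adduct, which the ash run did not read. While mono adduct grows about evenly, its lifetime against reagent (pseudo-first-order, reagent taken as charged) is the run time over 2 times the ratio at that c(reagent).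

That gave me a ladder. In the ash run mono adduct read 1.5% at 1.33 min, so on the lowest rung I read a lag of about that length. Next came the mono lifetime in alpha, 2.72 min, shorter than the run of 5.0 min. The mono lifetime in delta, 16.3 min, lay beyond the run. So I expected bis over mono of 0.153 in delta and about level at 0.918 in alpha. The readings gave me no figure for the dissolving of the solid.

The forecast named solid substrate for delta and solid substrate for alpha, “with about half still solid”, and put bis adduct in alpha at 15%.

Of the four asked about, delta ended with solid substrate largest at 17.1%. Of the same four, alpha ended with bis adduct largest at 24.3%, and solid substrate at 0%.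

    2 reagent → homo dimer (k = 0.0250 L mol⁻¹ min⁻¹)
    starting material + reagent → mono adduct + by-product (k = 0.150 L mol⁻¹ min⁻¹)
    starting material + reagent → other mono adduct + by-product (k = 0.0730 L mol⁻¹ min⁻¹)
    reagent + mono adduct → bis adduct + by-product (k = 0.300 L mol⁻¹ min⁻¹)
    solid substrate ⇌ starting material, rate k5*(cs5 - [starting material]) while solid is left; crystals form when [starting material] > cs5 (solubility = 0.630 M, k = 0.350 min⁻¹)
    reagent + other mono adduct → bis adduct + by-product (k = 0.210 L mol⁻¹ min⁻¹)

In alpha, concentrations as charged, mono adduct has a half-life of 1.1 min by its step to bis adduct, about half the 2.3 min of starting material by its step to mono adduct. The bis ratio at the end of alpha came to 0.687 L mol⁻¹, against the ash reading of 0.450 L mol⁻¹, and in the neighbour of alpha with 1.2 M of reagent, which ended with 12.8% bis adduct beside 15.7% mono adduct, it came to 0.679 L mol⁻¹.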